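| flask | Z | D | Q | remark | time |
|---|---|---|---|---|---|
| cedar | 0.050 M | 0.050 M | 3 equiv | run made earlier |  |
| alder | 0.10 M | 0.10 M | 3 equiv | run made earlier |  |
| beta | 0.050 M | 0.050 M | 3.00 equiv | a single well-mixed tank run continuously and read at steady state, 40.0 h in it on average |  |
| epsilon | 0.050 M | 0.050 M | 3.00 equiv | a single well-mixed tank run continuously and read at steady state, 4.0 h in it on average |  |
| gamma | 0.050 M | 0.050 M | 3.00 equiv | a closed flask charged with all of it at once and left for 4.0 h | 4.0 h |
| theta | 0.050 M | 0.050 M | 3.00 equiv | a tube with plug flow, the mixed feed as stated, residence time 4.0 h | 4.0 h |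

cedar run (percent of the Z and D together charged)

| time / h | L / % | G / % | Z / % |
|---|---|---|---|
| 1.00 | 17.7 | 13.9 | 28.4 |
| 2.00 | 23.8 | 22.5 | 19.9 |
| 3.00 | 27.7 | 27.1 | 16.0 |
| 4.00 | 30.1 | 29.9 | 13.4 |

alder run (percent of the Z and D together charged)

| time / min | L / % | G / % | Z / % |
|---|---|---|---|
| 20.0 | 15.9 | 8.9 | 32.8 |
| 40.0 | 22.2 | 17.0 | 23.9 |
| 50.0 | 24.6 | 20.4 | 20.9 |
| 80.0 | 28.2 | 27.0 | 14.3 |

(scatter of a reading: 0.3 percentage points)

- Q is single-handed; Z and D are mirror images of each other, charged as a racemate, each of them at the stated concentration
- the stated concentrations are those of everything mixed, before any reaction; amounts are the same in each set-up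
- the numbers in the tables scatter with a standard deviation of 0.3 percentage points
- reactions considered so far: Q + Z -> L; Q + D -> G; Z <-> D; Q <-> J; L <-> G; Q -> E
- the earlier runs were made in a closed, stirred flask
- the handed part of Q does not stay in what it makes, so the products of the two hands are mirror images too

* the set-up with the highest share of L in all that became L or G, at the outlet or at the end ("none" if the first two lie within 2 percentage points) (beta / epsilon / gamma / theta / none)
* share of L in all that became L or G, at the outlet or at the end, beta
* share of L in all that became L or G, at the outlet or at the end, epsilon
* share of L in all that became L or G, at the outlet or at the end, gamma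
* share of L in all that became L or G, at the outlet or at the end, theta

- In a one-step world Z becomes L, D becomes G and each stays what it is, yet in the cedar run the gap between L and G shrinks from 3.8 percentage points at the first reading to 0.2 points at the last, so the gap is what I watch, since L and G evidently turn into each other.
- I take D from the balance and read from the first cedar reading that D reacts at 0.395 of the pace of Z (the inverse of the selectivity factor), and the gap's balance around the second reading, where the formed excess, the difference of the two formation rates over their sum, is 0.198, gives as a reading a forgetting rate, the pace at which the gap between L and G decays by their turning into each other, of 2.99 h⁻¹.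
- In a well-mixed tank at steady state the outflow removes the sum and the gap alike, but forgetting removes the gap as well, so the memory, the part of the formed excess that reaches the outlet, is one over one plus forgetting rate times residence time, 0.0771 in epsilon, and the share of L in such a tank is one half plus half the formed excess times the memory.
- My first round takes the excess of the charge, 0.434, and gives 51.7% for epsilon; going round again with the mean cedar decay of Z, 0.329 h⁻¹, puts Z at 21.6% and D at 32.9% by my estimate, so the excess falls to 0.249 and the share to 51.0%.
- The memory serves the two tanks but not the other two set-ups: gamma and theta, a closed flask and a plug-flow tube with the charge and time of cedar, repeat its last reading, 50.2%, beta's memory is 0.00828 and gives 50.2%, and even my first round for epsilon stands only 1.5 points above cedar, so I say none.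
- The forecast also says none, with 50.2%, 51.6%, 50.1% and 50.1% for beta, epsilon, gamma and theta, its epsilon above my second round, and for beta it holds that “racemisation outruns everything”.
- The epsilon tank gives 51.4%, and the answer is none.

    Q + Z → L (k = 0.0960 M⁻¹ min⁻¹)
    Q + D → G (k = 0.0340 M⁻¹ min⁻¹)
    Z ⇌ D (k = 0.00140 min⁻¹)
    Q ⇌ J (K = 0.210, k = 0.0400 min⁻¹)
    L ⇌ G (k = 0.0230 min⁻¹)
    Q → E (k = 0.00310 min⁻¹)

- The step from Q to J makes no difference to that epsilon share. Divided by the memory, the epsilon share asks for a formed excess of 0.369, and that excess, taken unchanged into beta with its memory, gives 50.2%, while the beta tank stands at 50.2%.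

Readings and results were generated by integration with made-up constants, noise included.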